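Readings and results were generated by integration with made-up constants; the scatter is artificial.

4 questions stand on this flask, and I answer them through one quantity.

in all of them: starting material 25 mM

| charge | reagent | remark | time |
|---|---|---|---|
| beta | 10 mM | run made earlier |  |
| alpha | 22 mM | run made earlier |  |
| flask | 15.0 mM |  | 15 d |

| run | time / d | starting material / % | target / % |
|---|---|---|---|
| beta | 2.50 | 60.4 | 36.3 |
| beta | 5.00 | 59.5 | 35.3 |
| beta | 8.00 | 59.8 | 35.9 |
| beta | 10.0 | 60.2 | 35.9 |
| beta | 12.0 | 59.7 | 35.3 |
| beta | 15.0 | 59.7 | 36.0 |
| alpha | 2.50 | 12.9 | 77.0 |
| alpha | 5.00 | 12.2 | 77.2 |
| alpha | 8.00 | 12.2 | 77.6 |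
| alpha | 10.0 | 11.9 | 76.4 |
| alpha | 12.0 | 11.5 | 77.6 |
| alpha | 15.0 | 12.2 | 78.2 |

(each reading ± 0.5 percentage points)

- the reaction counts as stopped when no species that holds the starting material changes by six tenths of a point or more over the second half of the time

1. at 15 d, what has stopped the reaction, if anything has (forward and back rates have come level / all of the starting material has reacted / it is still moving / the reagent has run out first)
2. share of the starting material used up at 15 d
3. target at 15 d, in percent of the starting material charged
4. isomer of the product at 15 d, in percent of the starting material charged

Beta and alpha are both flat from their first reading, 2.50 d. I call the reagent charge divided by the starting-material charge the reagent ceiling, 60.0 % of the charge in this flask. In its last reading beta has used 40.3 % against a ceiling of 40.0 %, and alpha 87.8 % against 88.0 %, each within the scatter of 0.5 percentage points. So I read the reagent as the limiting reagent, used one to one, and the ceiling is my bound from above.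

From below, beta gives 40.3 %, since this flask holds the same starting material and more reagent. I tighten that with alpha, which stood flat at 2.50 d, earlier than the 15 d allowed here. Scaling the ceiling by alpha's ratio of used fraction to ceiling gives 59.9 %.

The forecast says the reagent has run out first, with 60 % used, 53.2 % target and 6.8 % isomer of the product, on the ground “These match the reagent charged in each run”. Its conversion stands at my ceiling, the top of the bracket from 59.9 % to 60.0 %.

In the flask at 15 d, the reagent has run out first, with 0.0069 % of its charge left; 60.0 % of the starting material is used, with 53.1 % target and 6.90 % isomer of the product, so the conversion stands at the ceiling.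

    reagent → decomposition product (k = 7.90 × 10⁻⁷ min⁻¹)
    target ⇌ isomer of the product (K = 0.130, k = 0.00260 min⁻¹)
    starting material + reagent → target, rate k3*[starting material]*[reagent]^1.5 (k = 8.90 M⁻¹·⁵ min⁻¹)

At 0.0259 d the half-life of starting material by its step with reagent is 0.083 d, shorter than the 610 d half-life of reagent by passing into decomposition product. At 15.0 d the flask holds 0.0069 % of its reagent charge and 0.00155 mM of decomposition product. The neighbour charged with 3.8 mM of reagent has a ceiling of 15.2 %, and its conversion stands at 15.2 %.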